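**Strategy.** The flavonol is cut at O1–C8a. O1 is an aryl ether oxygen on ring A whose carbon C8a lies ortho to C4a, the carbon carrying the C4 carbonyl, so this bond can be forged by addition–elimination on a fluorinated ring A. The key step lets the enol oxygen of a 2-(methoxymethoxy)-1,3-diketone displace one ortho fluoride of a 2,4,6-trifluorobenzoyl group. This closes ring C in a single operation and leaves the C5 and C7 fluorides as handles for the ring A oxygens and the C8 1,1-dimethylallyl group. The precursor is the diketone joining the trifluorophenyl ketone and the MOM-protected 2,2-dimethylchromene of ring B through a MOM-oxygenated central carbon.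

Key step: step 9

Remark on the chemistry: the target has no stereocentre; 14 and 15 carry transient stereocentres and are used as racemic mixtures.

Step 1
Reactants: 1 methyl glycolate
Product: 2 methyl 2-(methoxymethoxy)acetate
Conditions: MOMCl, iPr2NEt, CH2Cl2, 0 °C to rt
Reagents that add atoms: chloromethyl methyl ether (MOMCl), COCCl
Why: O-alkylation of the primary alcohol by the chloromethyl ether under amine base (MOM acetal formation) is routine and leaves the ester untouched.

Step 2
Reactants: 2 methyl 2-(methoxymethoxy)acetate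
Product: 3 N-methoxy-2-(methoxymethoxy)-N-methylacetamide
Conditions: MeNH(OMe)·HCl, iPrMgCl, THF, −20 °C
Reagents that add atoms: N,O-dimethylhydroxylamine hydrochloride, CNOC.Cl
Why: the chloromagnesium amide generated in the flask should attack the methyl ester faster than the Grignard reagent does (ester aminolysis to an N-methoxy-N-methylamide), and the MOM acetal is inert to base.

Step 3
Reactants: 4 1,3,5-trifluorobenzene; 3 N-methoxy-2-(methoxymethoxy)-N-methylacetamide
Product: 6 2-(methoxymethoxy)-1-(2,4,6-trifluorophenyl)ethan-1-one, via 2,4,6-trifluorophenyllithium 5 (not isolated)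
Conditions: n-BuLi, THF, −78 °C; then 3, −78 °C; aq. NH4Cl
Reagents that add atoms: none
Why: the ring C–H flanked by two fluorines is deprotonated cleanly at −78 °C, where the aryllithium does not eliminate LiF, and its addition to the N-methoxy-N-methylamide stops at the chelated tetrahedral adduct so that the ketone appears only on quench (Weinreb ketone synthesis).

Step 4
Reactants: 7 3,4-dihydroxybenzaldehyde; 8 3-chloro-3-methylbut-1-yne
Product: 9 3-hydroxy-4-[(2-methylbut-3-yn-2-yl)oxy]benzaldehyde
Conditions: K2CO3 (1.1 equiv), KI, CuI (cat.), acetone, 55 °C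
Reagents that add atoms: none
Why: the 4-OH, para to the formyl group, is by far the more acidic phenol, so a slight excess of carbonate should form mainly the 4-phenoxide, which is alkylated by the copper-activated tertiary propargylic chloride (copper-assisted propargylic etherification of a phenol).

Step 5
Reactants: 9 3-hydroxy-4-[(2-methylbut-3-yn-2-yl)oxy]benzaldehyde
Product: 10 3-(methoxymethoxy)-4-[(2-methylbut-3-yn-2-yl)oxy]benzaldehyde
Conditions: MOMCl, iPr2NEt, CH2Cl2, 0 °C to rt
Reagents that add atoms: chloromethyl methyl ether (MOMCl), COCCl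
Why: MOM protection of the remaining phenol under amine base is standard and neither the aldehyde nor the terminal alkyne reacts.

Step 6
Reactants: 10 3-(methoxymethoxy)-4-[(2-methylbut-3-yn-2-yl)oxy]benzaldehyde
Product: 12 8-(methoxymethoxy)-2,2-dimethyl-2H-chromene-6-carbaldehyde, via allenylphenol 11 (not isolated)
Conditions: N,N-diethylaniline, 190 °C
Reagents that add atoms: none
Why: the aryl propargyl ether should undergo a [3,3] shift (propargyl Claisen rearrangement) to the only free ortho carbon, and the resulting allenylphenol should close to the 2,2-dimethylchromene by 1,5-hydrogen shift and oxa-6π electrocyclisation, the MOM ether and aldehyde tolerating neutral heating.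

Step 7
Reactants: 6 2-(methoxymethoxy)-1-(2,4,6-trifluorophenyl)ethan-1-one; 12 8-(methoxymethoxy)-2,2-dimethyl-2H-chromene-6-carbaldehyde
Product: 14 3-hydroxy-2-(methoxymethoxy)-3-[8-(methoxymethoxy)-2,2-dimethyl-2H-chromen-6-yl]-1-(2,4,6-trifluorophenyl)propan-1-one (racemic syn/anti mixture), via lithium enolate 13 (not isolated)
Conditions: LiN(SiMe3)2, THF, −78 °C; then 12, −78 °C; aq. NH4Cl at −78 °C
Reagents that add atoms: none
Why: kinetic deprotonation should give the chelated Z-enolate, which adds to the non-enolisable aldehyde at −78 °C (crossed aldol addition), the cold quench preventing retro-aldol and premature fluoride displacement; the two new stereocentres form without control as a racemic syn/anti mixture, which is harmless because steps 8 and 9 erase both.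

Step 8
Reactants: 14 3-hydroxy-2-(methoxymethoxy)-3-[8-(methoxymethoxy)-2,2-dimethyl-2H-chromen-6-yl]-1-(2,4,6-trifluorophenyl)propan-1-one
Product: 15 2-(methoxymethoxy)-1-(2,4,6-trifluorophenyl)-3-[8-(methoxymethoxy)-2,2-dimethyl-2H-chromen-6-yl]propane-1,3-dione (racemic at C2)
Conditions: IBX, EtOAc, 75 °C
Reagents that add atoms: none
Why: oxidation of the secondary benzylic alcohol by pentavalent iodine (IBX oxidation) is a reliable way from β-hydroxy ketones to 1,3-diketones without C–C cleavage, and the MOM acetals, aryl fluorides and chromene alkene are inert to it.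

Step 9
Reactants: 15 2-(methoxymethoxy)-1-(2,4,6-trifluorophenyl)-3-[8-(methoxymethoxy)-2,2-dimethyl-2H-chromen-6-yl]propane-1,3-dione
Product: 16 5,7-difluoro-3-(methoxymethoxy)-2-[8-(methoxymethoxy)-2,2-dimethyl-2H-chromen-6-yl]-4H-chromen-4-one
Conditions: K2CO3, DMF, rt to 40 °C
Reagents that add atoms: none
Why: K2CO3 removes the acidic C2 proton of the 2-alkoxy-1,3-diketone, and the enolate oxygen on the ring B carbonyl adds to an ortho C–F carbon of the trifluorobenzoyl ring to give a Meisenheimer adduct stabilised by the ortho ketone and the remaining fluorines; loss of fluoride then forms O1–C8a (addition–elimination SNAr). The closest known reaction type is the base-mediated intramolecular SNAr of 1-(2-fluoroaryl)-1,3-diketones to chromones and flavones. Ring C, the only ring formed, closes in a 6-exo-trig mode through oxygen, since attack through the other enolate oxygen or through carbon would need a four-membered ring. No stereocentre is created, and the racemic C2 centre of 15 becomes the sp2 carbon C3. The step needs O-arylation to outrun retro-Claisen cleavage of the diketone and intermolecular attack at the para fluoride, which the mild dry carbonate base, the six-membered intramolecular transition state and the strongly activated arene should secure. Regiochemistry is no issue because the two ortho fluorines are equivalent, so only 16 can form.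

Step 10
Reactants: 16 5,7-difluoro-3-(methoxymethoxy)-2-[8-(methoxymethoxy)-2,2-dimethyl-2H-chromen-6-yl]-4H-chromen-4-one; 17 3-methylbut-2-en-1-ol
Product: 19 5-fluoro-3-(methoxymethoxy)-2-[8-(methoxymethoxy)-2,2-dimethyl-2H-chromen-6-yl]-7-[(3-methylbut-2-en-1-yl)oxy]-4H-chromen-4-one, via sodium prenyloxide 18 (not isolated)
Conditions: NaH, DMF, 0 °C; then 16 (1.0 equiv), −20 to 0 °C
Reagents that add atoms: none
Why: in DMF the free alkoxide should attack C7, para to the C4 carbonyl and less hindered than the peri carbon C5 (intermolecular SNAr), while one equivalent at low temperature and the deactivating new alkoxy group hold back a second substitution.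

Step 11
Reactants: 19 5-fluoro-3-(methoxymethoxy)-2-[8-(methoxymethoxy)-2,2-dimethyl-2H-chromen-6-yl]-7-[(3-methylbut-2-en-1-yl)oxy]-4H-chromen-4-one
Product: 20 5-[(4-methoxybenzyl)oxy]-3-(methoxymethoxy)-2-[8-(methoxymethoxy)-2,2-dimethyl-2H-chromen-6-yl]-7-[(3-methylbut-2-en-1-yl)oxy]-4H-chromen-4-one
Conditions: 4-methoxybenzyl alcohol, NaH, THF, 0 to 60 °C
Reagents that add atoms: 4-methoxybenzyl alcohol, COc1ccc(CO)cc1
Why: the remaining fluoride sits ortho to the C4 carbonyl and should be displaced by the sodium alkoxide with help from sodium coordination to that carbonyl (SNAr), installing O5 as an acid-labile ether that cannot hydrogen-bond to C4=O.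

Step 12
Reactants: 20 5-[(4-methoxybenzyl)oxy]-3-(methoxymethoxy)-2-[8-(methoxymethoxy)-2,2-dimethyl-2H-chromen-6-yl]-7-[(3-methylbut-2-en-1-yl)oxy]-4H-chromen-4-one
Product: 21 7-hydroxy-5-[(4-methoxybenzyl)oxy]-3-(methoxymethoxy)-2-[8-(methoxymethoxy)-2,2-dimethyl-2H-chromen-6-yl]-8-(2-methylbut-3-en-2-yl)-4H-chromen-4-one
Conditions: N,N-diethylaniline, 180 °C, argon
Reagents that add atoms: none
Why: the aryl prenyl ether should undergo an aromatic Claisen rearrangement that delivers the dimethyl-bearing allyl terminus to an ortho carbon; C8 is expected over C6 because, with O5 etherified and unable to chelate the carbonyl, the pyranone ring gives the C7–C8 bond the higher double-bond character and C6 is flanked by the bulky benzyl ether.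

Step 13
Reactants: 21 7-hydroxy-5-[(4-methoxybenzyl)oxy]-3-(methoxymethoxy)-2-[8-(methoxymethoxy)-2,2-dimethyl-2H-chromen-6-yl]-8-(2-methylbut-3-en-2-yl)-4H-chromen-4-one
Product: 22 Broussonol A, 3,5,7-trihydroxy-2-(8-hydroxy-2,2-dimethyl-2H-chromen-6-yl)-8-(2-methylbut-3-en-2-yl)-4H-chromen-4-one
Conditions: HCl (3 M aq.), MeOH, 50 °C
Reagents that add atoms: none
Why: acid-catalysed methanolysis should cleave both MOM acetals and solvolyse the peri 5-O-(4-methoxybenzyl) ether, whose cation is captured by the solvent (global acidic deprotection), under conditions mild enough for the chromene alkene and the terminal vinyl group.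

**Compound list**

1 | methyl glycolate | COC(=O)CO | starting material
2 | methyl 2-(methoxymethoxy)acetate | COCOCC(=O)OC | intermediate
3 | N-methoxy-2-(methoxymethoxy)-N-methylacetamide | COCOCC(=O)N(C)OC | intermediate
4 | 1,3,5-trifluorobenzene | Fc1cc(F)cc(F)c1 | starting material
5 | 2,4,6-trifluorophenyllithium | [Li]c1c(F)cc(F)cc1F | intermediate
6 | 2-(methoxymethoxy)-1-(2,4,6-trifluorophenyl)ethan-1-one | COCOCC(=O)c1c(F)cc(F)cc1F | intermediate
7 | 3,4-dihydroxybenzaldehyde | O=Cc1ccc(O)c(O)c1 | starting material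
8 | 3-chloro-3-methylbut-1-yne | CC(C)(Cl)C#C | starting material
9 | 3-hydroxy-4-[(2-methylbut-3-yn-2-yl)oxy]benzaldehyde | C#CC(C)(C)Oc1ccc(C=O)cc1O | intermediate
10 | 3-(methoxymethoxy)-4-[(2-methylbut-3-yn-2-yl)oxy]benzaldehyde | C#CC(C)(C)Oc1ccc(C=O)cc1OCOC | intermediate
11 | 4-hydroxy-3-(methoxymethoxy)-5-(3-methylbuta-1,2-dien-1-yl)benzaldehyde | CC(C)=C=Cc1cc(C=O)cc(OCOC)c1O | intermediate
12 | 8-(methoxymethoxy)-2,2-dimethyl-2H-chromene-6-carbaldehyde | COCOc1cc(C=O)cc2C=CC(C)(C)Oc12 | intermediate
13 | lithium (Z)-2-(methoxymethoxy)-1-(2,4,6-trifluorophenyl)ethen-1-olate | [Li]O/C(=C\OCOC)c1c(F)cc(F)cc1F | intermediate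
14 | 3-hydroxy-2-(methoxymethoxy)-3-[8-(methoxymethoxy)-2,2-dimethyl-2H-chromen-6-yl]-1-(2,4,6-trifluorophenyl)propan-1-one (racemic syn/anti mixture) | O=C(c1c(F)cc(F)cc1F)C(OCOC)C(O)c1cc(OCOC)c2c(c1)C=CC(C)(C)O2 | intermediate
15 | 2-(methoxymethoxy)-1-(2,4,6-trifluorophenyl)-3-[8-(methoxymethoxy)-2,2-dimethyl-2H-chromen-6-yl]propane-1,3-dione (racemic at C2) | O=C(c1c(F)cc(F)cc1F)C(OCOC)C(=O)c1cc(OCOC)c2c(c1)C=CC(C)(C)O2 | intermediate
16 | 5,7-difluoro-3-(methoxymethoxy)-2-[8-(methoxymethoxy)-2,2-dimethyl-2H-chromen-6-yl]-4H-chromen-4-one | O=c1c(OCOC)c(-c2cc(OCOC)c3c(c2)C=CC(C)(C)O3)oc2cc(F)cc(F)c12 | intermediate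
17 | 3-methylbut-2-en-1-ol | CC(C)=CCO | starting material
18 | sodium 3-methylbut-2-en-1-olate | [Na+].[O-]CC=C(C)C | intermediate
19 | 5-fluoro-3-(methoxymethoxy)-2-[8-(methoxymethoxy)-2,2-dimethyl-2H-chromen-6-yl]-7-[(3-methylbut-2-en-1-yl)oxy]-4H-chromen-4-one | O=c1c(OCOC)c(-c2cc(OCOC)c3c(c2)C=CC(C)(C)O3)oc2cc(OCC=C(C)C)cc(F)c12 | intermediate
20 | 5-[(4-methoxybenzyl)oxy]-3-(methoxymethoxy)-2-[8-(methoxymethoxy)-2,2-dimethyl-2H-chromen-6-yl]-7-[(3-methylbut-2-en-1-yl)oxy]-4H-chromen-4-one | O=c1c(OCOC)c(-c2cc(OCOC)c3c(c2)C=CC(C)(C)O3)oc2cc(OCC=C(C)C)cc(OCc4ccc(OC)cc4)c12 | intermediate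
21 | 7-hydroxy-5-[(4-methoxybenzyl)oxy]-3-(methoxymethoxy)-2-[8-(methoxymethoxy)-2,2-dimethyl-2H-chromen-6-yl]-8-(2-methylbut-3-en-2-yl)-4H-chromen-4-one | O=c1c(OCOC)c(-c2cc(OCOC)c3c(c2)C=CC(C)(C)O3)oc2c(C(C)(C)C=C)c(O)cc(OCc4ccc(OC)cc4)c12 | intermediate
22 | Broussonol A, 3,5,7-trihydroxy-2-(8-hydroxy-2,2-dimethyl-2H-chromen-6-yl)-8-(2-methylbut-3-en-2-yl)-4H-chromen-4-one | C=CC(C)(C)c1c(O)cc(O)c2c(=O)c(O)c(-c3cc(O)c4c(c3)C=CC(C)(C)O4)oc12 | target

**Step count.** Total: 13 steps. Longest linear sequence: 10 steps (from 7 through steps 4 to 13; the sequence from 1 through steps 1 to 3 and 7 to 13 is equally long).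

**Steps most likely to fail**

Step 12. The allyl unit may migrate to C6 in place of C8, the new 1,1-dimethylallyl group may isomerise further (abnormal Claisen shift), the freed 7-OH may add across the vinyl group, or the prenyl group may be lost on heating. The fallback replaces the sigmatropic shift by a cross-coupling; it sets out from 16 and comes back to the route at 22. Treating 16 with an excess of sodium (4-methoxyphenyl)methanolate in DMF should give, by double SNAr, 5,7-bis[(4-methoxybenzyl)oxy]-3-(methoxymethoxy)-2-[8-(methoxymethoxy)-2,2-dimethyl-2H-chromen-6-yl]-4H-chromen-4-one F1. N-Iodosuccinimide in MeCN at 0 °C should then iodinate C8, the usual site in fully etherified 5,7-dioxygenated flavones, to give 8-iodo-5,7-bis[(4-methoxybenzyl)oxy]-3-(methoxymethoxy)-2-[8-(methoxymethoxy)-2,2-dimethyl-2H-chromen-6-yl]-4H-chromen-4-one F2. A branch-selective Suzuki–Miyaura coupling with 3-methylbut-2-enylboronic acid pinacol ester (Pd(OAc)2, a bulky biarylphosphine, K3PO4, MeCN/water) should give 5,7-bis[(4-methoxybenzyl)oxy]-3-(methoxymethoxy)-2-[8-(methoxymethoxy)-2,2-dimethyl-2H-chromen-6-yl]-8-(2-methylbut-3-en-2-yl)-4H-chromen-4-one F3. Acid methanolysis as in step 13 then gives 22.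

Step 9. Retro-Claisen cleavage of the diketone by adventitious hydroxide, or intermolecular attack on the para fluoride, may outrun the ring closure. The fallback builds ring C from a phenol by oxidative cyclisation; it sets out from 12 and comes back at 16. Claisen–Schmidt condensation of 12 with commercial 1-(2,4-difluoro-6-hydroxyphenyl)ethanone (CC(=O)c1c(O)cc(F)cc1F; KOH, EtOH) should give (E)-1-(2,4-difluoro-6-hydroxyphenyl)-3-[8-(methoxymethoxy)-2,2-dimethyl-2H-chromen-6-yl]prop-2-en-1-one F4. Algar–Flynn–Oyamada oxidation (H2O2, NaOH, MeOH) should give 5,7-difluoro-3-hydroxy-2-[8-(methoxymethoxy)-2,2-dimethyl-2H-chromen-6-yl]-4H-chromen-4-one F5; the small fluorine at the 6'-position is expected to limit diversion to the aurone. MOMCl and iPr2NEt in CH2Cl2 then give 16.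

Step 10. Attack at C5 may compete with attack at C7, or both fluorides may be displaced. The fallback reverses the order of the two substitutions under chelation control; it sets out from 16 and comes back at 20. Sodium (4-methoxyphenyl)methanolate in toluene at 0 °C to rt, where the sodium ion bound to the C4 carbonyl delivers the alkoxide to the ortho carbon C5, should give 7-fluoro-5-[(4-methoxybenzyl)oxy]-3-(methoxymethoxy)-2-[8-(methoxymethoxy)-2,2-dimethyl-2H-chromen-6-yl]-4H-chromen-4-one F6. Sodium prenyloxide 18 in DMF then displaces the remaining para fluoride to give 20.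

**Further compounds**

F1 | step 12 | 5,7-bis[(4-methoxybenzyl)oxy]-3-(methoxymethoxy)-2-[8-(methoxymethoxy)-2,2-dimethyl-2H-chromen-6-yl]-4H-chromen-4-one | O=c1c(OCOC)c(-c2cc(OCOC)c3c(c2)C=CC(C)(C)O3)oc2cc(OCc4ccc(OC)cc4)cc(OCc4ccc(OC)cc4)c12
F2 | step 12 | 8-iodo-5,7-bis[(4-methoxybenzyl)oxy]-3-(methoxymethoxy)-2-[8-(methoxymethoxy)-2,2-dimethyl-2H-chromen-6-yl]-4H-chromen-4-one | O=c1c(OCOC)c(-c2cc(OCOC)c3c(c2)C=CC(C)(C)O3)oc2c(I)c(OCc4ccc(OC)cc4)cc(OCc4ccc(OC)cc4)c12
F3 | step 12 | 5,7-bis[(4-methoxybenzyl)oxy]-3-(methoxymethoxy)-2-[8-(methoxymethoxy)-2,2-dimethyl-2H-chromen-6-yl]-8-(2-methylbut-3-en-2-yl)-4H-chromen-4-one | O=c1c(OCOC)c(-c2cc(OCOC)c3c(c2)C=CC(C)(C)O3)oc2c(C(C)(C)C=C)c(OCc4ccc(OC)cc4)cc(OCc4ccc(OC)cc4)c12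
F4 | step 9 | (E)-1-(2,4-difluoro-6-hydroxyphenyl)-3-[8-(methoxymethoxy)-2,2-dimethyl-2H-chromen-6-yl]prop-2-en-1-one | O=C(/C=C/c1cc(OCOC)c2c(c1)C=CC(C)(C)O2)c1c(O)cc(F)cc1F
F5 | step 9 | 5,7-difluoro-3-hydroxy-2-[8-(methoxymethoxy)-2,2-dimethyl-2H-chromen-6-yl]-4H-chromen-4-one | O=c1c(O)c(-c2cc(OCOC)c3c(c2)C=CC(C)(C)O3)oc2cc(F)cc(F)c12
F6 | step 10 | 7-fluoro-5-[(4-methoxybenzyl)oxy]-3-(methoxymethoxy)-2-[8-(methoxymethoxy)-2,2-dimethyl-2H-chromen-6-yl]-4H-chromen-4-one | O=c1c(OCOC)c(-c2cc(OCOC)c3c(c2)C=CC(C)(C)O3)oc2cc(F)cc(OCc4ccc(OC)cc4)c12
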